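**Retrosynthetic overview**

1. Target 22 comes from the stilbene 21 by one hydrogenation (C=C and three benzyl ethers); 21 comes from a Wittig union of the ring-C benzylphosphonium salt 17 with the ring-D aldehyde 19.
2. The strategy rests on ring C, the 1,4-disubstituted benzene whose C1 carries the diaryl ether oxygen to ring B and whose C4 carries the CH2CH2 bridge to ring D. It is built from methyl coumalate 13 and the aryl ethynyl ether 12 by [4+2] cycloaddition and CO2 loss, with the aryl–O bond already present.
3. 12 comes from phenol 6 and trichloroethylene 7 (addition, then double dechlorination with BuLi).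
4. 6 comes from 3,4-dihydroxybenzaldehyde 1 (ring B) and the 3-methoxybenzyl phosphonium salt 3 (ring A) by Wittig olefination and diimide reduction.
5. Rings A, B and D are bought as arenes; ring C is the only ring formed.

Key step: step 6

Assumption: the target has no stereocentre and no stereogenic axis, so it is achiral and needs no enantiocontrol; stilbenes 5 and 21 may be E/Z mixtures because both double bonds are later saturated. Compounds 3 and 18 are taken as purchasable.

**Route**

Step 1
Reactants: 1 3,4-dihydroxybenzaldehyde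
Product: 2 4-(benzyloxy)-3-hydroxybenzaldehyde
Conditions: BnBr (1.0 equiv), NaHCO3 (1.5 equiv), DMF, 40 °C
Reagents that add atoms: benzyl bromide, BrCc1ccccc1
Why: Williamson etherification in which only the more acidic 4-OH (para to the formyl group) is ionised by the weak base, so monobenzylation should occur at O4.

Step 2
Reactants: 2 4-(benzyloxy)-3-hydroxybenzaldehyde; 3 (3-methoxybenzyl)triphenylphosphonium chloride
Product: 5 2-(benzyloxy)-5-[2-(3-methoxyphenyl)ethenyl]phenol (E/Z mixture), via phosphonium ylide 4 (not isolated)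
Conditions: 3 (1.3 equiv), KOtBu (2.5 equiv), THF, 0 °C; then 2, 0 °C to rt
Reagents that add atoms: none
Why: Wittig olefination of the semi-stabilised benzylic ylide with the aryl aldehyde, the extra base holding the meta-phenol as its phenoxide, which is not conjugated with the formyl group and so should not shut down addition.

Step 3
Reactants: 5 2-(benzyloxy)-5-[2-(3-methoxyphenyl)ethenyl]phenol
Product: 6 2-(benzyloxy)-5-[2-(3-methoxyphenyl)ethyl]phenol
Conditions: TsNHNH2 (5 equiv), NaOAc (6 equiv), DME/H2O, reflux
Reagents that add atoms: none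
Why: Diimide reduction, in which diimide released from the sulfonyl hydrazide transfers H2 to the C=C bond in a concerted manner and cannot cleave the aryl benzyl ether that Pd-catalysed hydrogenation would remove.

Step 4
Reactants: 6 2-(benzyloxy)-5-[2-(3-methoxyphenyl)ethyl]phenol; 7 trichloroethylene
Product: 9 1-(benzyloxy)-2-{[(E)-1,2-dichloroethenyl]oxy}-4-[2-(3-methoxyphenyl)ethyl]benzene, via dichloroacetylene 8 (not isolated)
Conditions: 7 (1.5 equiv), K2CO3 (2 equiv), DMF, 70 °C
Reagents that add atoms: none
Why: Base-mediated elimination–addition, in which trichloroethylene loses HCl to dichloroacetylene and the phenoxide adds anti across it to give the (E)-1,2-dichlorovinyl aryl ether, the standard entry to aryl ynol ethers from phenols.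

Step 5
Reactants: 9 1-(benzyloxy)-2-{[(E)-1,2-dichloroethenyl]oxy}-4-[2-(3-methoxyphenyl)ethyl]benzene
Product: 12 1-(benzyloxy)-2-(ethynyloxy)-4-[2-(3-methoxyphenyl)ethyl]benzene, via chloroethynyl ether 10 (not isolated), via lithium aryloxyacetylide 11 (not isolated)
Conditions: n-BuLi (2.3 equiv), THF, −78 to −40 °C; then H2O, −78 °C; filtered through basic alumina and kept as a PhMe solution
Reagents that add atoms: none
Why: Dehydrochlorination by the first equivalent of BuLi gives the chloroalkyne, Cl/Li exchange with the second gives the lithium acetylide, and protonation gives the terminal ynol ether (dichlorovinyl ether to ynol ether conversion), the low temperature sparing the benzyl ether.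

Step 6
Reactants: 12 1-(benzyloxy)-2-(ethynyloxy)-4-[2-(3-methoxyphenyl)ethyl]benzene; 13 methyl coumalate (methyl 2-oxo-2H-pyran-5-carboxylate)
Product: 15 methyl 4-{2-(benzyloxy)-5-[2-(3-methoxyphenyl)ethyl]phenoxy}benzoate, via bicyclic lactone 14 (not isolated)
Conditions: 13 (2 equiv, recrystallised), BHT (cat.), PhMe, 100 °C, sealed tube, slow addition of 12
Reagents that add atoms: none
Why: Proposed new method: the electron-poor pyrone diene (C3=C4–C5=C6, LUMO lowered by the lactone carbonyl and the C5 ester) should take up the electron-rich ynol ether in an inverse-electron-demand [4+2] cycloaddition, the nucleophilic terminal alkyne CH bonding to C6 and the oxygen-bearing alkyne carbon to C3, to give the bridged 2-oxabicyclo[2.2.2]octa-5,7-dien-3-one 14. Lactone 14 then loses CO2 by retro-[4+2] at the reaction temperature, and because the 2π partner is an alkyne this extrusion delivers the benzene directly, with no oxidation or elimination step in which the aryloxy group could be lost. The closest known reaction type is the cycloaddition–decarboxylation of coumalates with ketene acetals, enol ethers and ynamines to give para-substituted benzoates. Ring C is closed as a six-membered carbocycle by intermolecular [4+2] annulation forming two C–C bonds (C6–CH and C3–C(OAr)), and no stereocentre remains after aromatisation. The step needs para regiochemistry (ether oxygen para to the ester carbon), which should follow from matching the largest LUMO coefficient at pyrone C6 with the β-carbon of the polarised aryloxyalkyne; slow addition of 12 to excess 13 should limit self-oligomerisation of the ynol ether.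

Step 7
Reactants: 15 methyl 4-{2-(benzyloxy)-5-[2-(3-methoxyphenyl)ethyl]phenoxy}benzoate
Product: 16 (4-{2-(benzyloxy)-5-[2-(3-methoxyphenyl)ethyl]phenoxy}phenyl)methanol
Conditions: LiAlH4, THF, 0 °C
Reagents that add atoms: none
Why: Hydride reduction of the aryl methyl ester to the benzylic alcohol, with the diaryl, benzyl and methyl ethers inert to LiAlH4.

Step 8
Reactants: 16 (4-{2-(benzyloxy)-5-[2-(3-methoxyphenyl)ethyl]phenoxy}phenyl)methanol
Product: 17 (4-{2-(benzyloxy)-5-[2-(3-methoxyphenyl)ethyl]phenoxy}benzyl)triphenylphosphonium bromide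
Conditions: PPh3·HBr (1.1 equiv), MeCN, reflux
Reagents that add atoms: triphenylphosphine hydrobromide, [Br-].[PH+](c1ccccc1)(c1ccccc1)c1ccccc1
Why: The para-aryloxy benzylic alcohol is activated by the phosphonium hydrobromide and captured by PPh3 (one-pot alcohol to phosphonium salt conversion), under acidity too weak to cleave the aryl benzyl ether.

Step 9
Reactants: 18 2,5-dihydroxybenzaldehyde
Product: 19 2,5-bis(benzyloxy)benzaldehyde
Conditions: BnBr (2.4 equiv), K2CO3 (3 equiv), DMF, 60 °C
Reagents that add atoms: benzyl bromide, BrCc1ccccc1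
Why: Double Williamson etherification, the excess of bromide and gentle heating carrying the hydrogen-bonded 2-OH to completion.

Step 10
Reactants: 17 (4-{2-(benzyloxy)-5-[2-(3-methoxyphenyl)ethyl]phenoxy}benzyl)triphenylphosphonium bromide; 19 2,5-bis(benzyloxy)benzaldehyde
Product: 21 1,4-bis(benzyloxy)-2-[2-(4-{2-(benzyloxy)-5-[2-(3-methoxyphenyl)ethyl]phenoxy}phenyl)ethenyl]benzene (E/Z mixture), via phosphonium ylide 20 (not isolated)
Conditions: KOtBu (1.1 equiv), THF, 0 °C; then 19, 0 °C to rt
Reagents that add atoms: none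
Why: Wittig olefination of the semi-stabilised benzylic ylide with the aryl aldehyde joins ring C to ring D, and the alkene geometry is irrelevant because the double bond is saturated next.

Step 11
Reactants: 21 1,4-bis(benzyloxy)-2-[2-(4-{2-(benzyloxy)-5-[2-(3-methoxyphenyl)ethyl]phenoxy}phenyl)ethenyl]benzene
Product: 22 2-[2-(4-{2-hydroxy-5-[2-(3-methoxyphenyl)ethyl]phenoxy}phenyl)ethyl]benzene-1,4-diol (target)
Conditions: H2 (1 atm), 10% Pd/C, degassed EtOAc/MeOH, rt; work-up under argon
Reagents that add atoms: none
Why: Heterogeneous catalytic hydrogenation saturates the stilbene C=C bond and hydrogenolyses the three aryl benzyl ethers in one operation, while the diaryl ether and the aryl methyl ether are stable to Pd/C and H2.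

**Compound list**

1 | 3,4-dihydroxybenzaldehyde | O=Cc1ccc(O)c(O)c1 | starting material
2 | 4-(benzyloxy)-3-hydroxybenzaldehyde | O=Cc1ccc(OCc2ccccc2)c(O)c1 | intermediate
3 | (3-methoxybenzyl)triphenylphosphonium chloride | COc1cccc(C[P+](c2ccccc2)(c2ccccc2)c2ccccc2)c1.[Cl-] | starting material
4 | (3-methoxybenzylidene)triphenylphosphorane (not isolated) | COc1cccc(C=P(c2ccccc2)(c2ccccc2)c2ccccc2)c1 | intermediate
5 | 2-(benzyloxy)-5-[2-(3-methoxyphenyl)ethenyl]phenol (E/Z mixture) | COc1cccc(C=Cc2ccc(OCc3ccccc3)c(O)c2)c1 | intermediate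
6 | 2-(benzyloxy)-5-[2-(3-methoxyphenyl)ethyl]phenol | COc1cccc(CCc2ccc(OCc3ccccc3)c(O)c2)c1 | intermediate
7 | trichloroethylene | ClC=C(Cl)Cl | starting material
8 | dichloroacetylene (not isolated) | ClC#CCl | intermediate
9 | 1-(benzyloxy)-2-{[(E)-1,2-dichloroethenyl]oxy}-4-[2-(3-methoxyphenyl)ethyl]benzene | Cl/C=C(/Cl)Oc1cc(CCc2cccc(OC)c2)ccc1OCc1ccccc1 | intermediate
10 | 1-(benzyloxy)-2-[(chloroethynyl)oxy]-4-[2-(3-methoxyphenyl)ethyl]benzene (not isolated) | ClC#COc1cc(CCc2cccc(OC)c2)ccc1OCc1ccccc1 | intermediate
11 | lithium {2-(benzyloxy)-5-[2-(3-methoxyphenyl)ethyl]phenoxy}acetylide (not isolated) | [Li]C#COc1cc(CCc2cccc(OC)c2)ccc1OCc1ccccc1 | intermediate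
12 | 1-(benzyloxy)-2-(ethynyloxy)-4-[2-(3-methoxyphenyl)ethyl]benzene | C#COc1cc(CCc2cccc(OC)c2)ccc1OCc1ccccc1 | intermediate
13 | methyl coumalate (methyl 2-oxo-2H-pyran-5-carboxylate) | COC(=O)C1=COC(=O)C=C1 | starting material
14 | methyl 8-{2-(benzyloxy)-5-[2-(3-methoxyphenyl)ethyl]phenoxy}-3-oxo-2-oxabicyclo[2.2.2]octa-5,7-diene-6-carboxylate (racemic, not isolated) | COC(=O)C1=CC2C(=O)OC1C=C2Oc1cc(CCc2cccc(OC)c2)ccc1OCc1ccccc1 | intermediate
15 | methyl 4-{2-(benzyloxy)-5-[2-(3-methoxyphenyl)ethyl]phenoxy}benzoate | COC(=O)c1ccc(Oc2cc(CCc3cccc(OC)c3)ccc2OCc2ccccc2)cc1 | intermediate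
16 | (4-{2-(benzyloxy)-5-[2-(3-methoxyphenyl)ethyl]phenoxy}phenyl)methanol | OCc1ccc(Oc2cc(CCc3cccc(OC)c3)ccc2OCc2ccccc2)cc1 | intermediate
17 | (4-{2-(benzyloxy)-5-[2-(3-methoxyphenyl)ethyl]phenoxy}benzyl)triphenylphosphonium bromide | [Br-].COc1cccc(CCc2ccc(OCc3ccccc3)c(Oc3ccc(C[P+](c4ccccc4)(c4ccccc4)c4ccccc4)cc3)c2)c1 | intermediate
18 | 2,5-dihydroxybenzaldehyde | O=Cc1cc(O)ccc1O | starting material
19 | 2,5-bis(benzyloxy)benzaldehyde | O=Cc1cc(OCc2ccccc2)ccc1OCc1ccccc1 | intermediate
20 | (4-{2-(benzyloxy)-5-[2-(3-methoxyphenyl)ethyl]phenoxy}benzylidene)triphenylphosphorane (not isolated) | COc1cccc(CCc2ccc(OCc3ccccc3)c(Oc3ccc(C=P(c4ccccc4)(c4ccccc4)c4ccccc4)cc3)c2)c1 | intermediate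
21 | 1,4-bis(benzyloxy)-2-[2-(4-{2-(benzyloxy)-5-[2-(3-methoxyphenyl)ethyl]phenoxy}phenyl)ethenyl]benzene (E/Z mixture) | COc1cccc(CCc2ccc(OCc3ccccc3)c(Oc3ccc(C=Cc4cc(OCc5ccccc5)ccc4OCc4ccccc4)cc3)c2)c1 | intermediate
22 | 2-[2-(4-{2-hydroxy-5-[2-(3-methoxyphenyl)ethyl]phenoxy}phenyl)ethyl]benzene-1,4-diol | COc1cccc(CCc2ccc(O)c(Oc3ccc(CCc4cc(O)ccc4O)cc3)c2)c1 | target

**Step count**

Total steps: 11. Longest linear sequence: 10 steps (steps 1–8, 10, 11, from 3,4-dihydroxybenzaldehyde); step 9 is the one-step side branch for ring D.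

**Steps most likely to fail**

1. Step 6 (proposed new method). The ynol ether may oligomerise or hydrate faster than it cycloadds, or bond formation may start at the wrong pyrone terminus and give the meta-benzoate. Fallback by known chemistry, with ring C bought and the diaryl ether made by nucleophilic aromatic substitution: setting out from phenol 6, heating with 4-fluorobenzaldehyde and K2CO3 in DMF at 120 °C should give 4-{2-(benzyloxy)-5-[2-(3-methoxyphenyl)ethyl]phenoxy}benzaldehyde F1. Reduction of this aldehyde with NaBH4 in MeOH/THF at 0 °C comes back to the route at alcohol 16.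

2. Step 5. The terminal ynol ether may be lost during protic quench, work-up and concentration (hydration to the aryl acetate, oligomerisation). Fallback with a C-silyl-capped, isolable ynol ether and a traceless silicon group: setting out from 9, the acetylide 11 is generated as before but trapped with Me3SiCl at −78 °C to give 1-(benzyloxy)-4-[2-(3-methoxyphenyl)ethyl]-2-{[(trimethylsilyl)ethynyl]oxy}benzene F2, which should survive chromatography. Heating F2 with 13 in toluene at 110–130 °C should pass through the silylated bicyclic lactone F3 (not isolated) and, after CO2 loss, give methyl 4-{2-(benzyloxy)-5-[2-(3-methoxyphenyl)ethyl]phenoxy}-3-(trimethylsilyl)benzoate F4, the silicon sitting on the nucleophilic alkyne carbon that bonds to pyrone C6. Protodesilylation of F4 with TFA in CH2Cl2 at rt (ipso protonation ortho to the aryloxy group) comes back to the route at ester 15.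

3. Step 3. Diimide may disproportionate faster than it reduces the stilbene, leaving alkene that is hard to separate from the bibenzyl. Fallback that makes the CH2–CH2 bridge without an alkene: setting out from aldehyde 2, addition of 3-methoxybenzylmagnesium chloride (2.5 equiv, THF, 0 °C; the first equivalent is consumed by the phenol) should give racemic 2-(benzyloxy)-5-[1-hydroxy-2-(3-methoxyphenyl)ethyl]phenol F5. Ionic deoxygenation of this para-benzyloxy-stabilised benzylic alcohol with Et3SiH and TFA in CH2Cl2 at 0 °C comes back to the route at phenol 6, bypassing 5.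

**Further compounds**

F1 | step 6 | 4-{2-(benzyloxy)-5-[2-(3-methoxyphenyl)ethyl]phenoxy}benzaldehyde | O=Cc1ccc(Oc2cc(CCc3cccc(OC)c3)ccc2OCc2ccccc2)cc1
F2 | step 5 | 1-(benzyloxy)-4-[2-(3-methoxyphenyl)ethyl]-2-{[(trimethylsilyl)ethynyl]oxy}benzene | C[Si](C)(C)C#COc1cc(CCc2cccc(OC)c2)ccc1OCc1ccccc1
F3 | step 5 | methyl 8-{2-(benzyloxy)-5-[2-(3-methoxyphenyl)ethyl]phenoxy}-3-oxo-7-(trimethylsilyl)-2-oxabicyclo[2.2.2]octa-5,7-diene-6-carboxylate (racemic, not isolated) | COC(=O)C1=CC2C(=O)OC1C([Si](C)(C)C)=C2Oc1cc(CCc2cccc(OC)c2)ccc1OCc1ccccc1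
F4 | step 5 | methyl 4-{2-(benzyloxy)-5-[2-(3-methoxyphenyl)ethyl]phenoxy}-3-(trimethylsilyl)benzoate | COC(=O)c1ccc(Oc2cc(CCc3cccc(OC)c3)ccc2OCc2ccccc2)c([Si](C)(C)C)c1
F5 | step 3 | 2-(benzyloxy)-5-[1-hydroxy-2-(3-methoxyphenyl)ethyl]phenol (racemic) | COc1cccc(CC(O)c2ccc(OCc3ccccc3)c(O)c2)c1
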